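**Plan**

- Feature: in the isochromanone (C1 lactone carbonyl, O2, C3, C4, C4a, C5, C6–OMe, C7, C8–OH, C8a) the oxygen-bearing C1, C8 and C6 and the alkylated C4a alternate around the benzene ring, as in a folded poly-β-carbonyl chain. The ring bond C4a–C8a can therefore be made by aldol condensation onto a ketone at C4a.
- Retrosynthesis: the lactone bond C1–O2 and the C6 O–CH3 bond are cut first, then the arene bond C4a–C8a, then the chain bonds C4a–C5 and C6–C7 (two Claisen-type acylations) and C3–C4 (malonate homologation of a C12 acid).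
- Forward: a silylated (R)-β-hydroxy Weinreb amide (C3, C4, C4a and the side chain) is joined to the dianion of acetylated 2,2,6-trimethyldioxinone (C5 to C8a and C1). The benzene ring closes first by aldol aromatisation; the lactone ring closes last by acyl transfer from the acetonide to the C3 oxygen, before debenzylation.
- Stereochemistry: the single stereocentre C3 (R) comes from Noyori hydrogenation of a β-keto ester with RuCl2[(R)-BINAP]; its C–O bond is never broken afterwards.

Key step: step 8

Remark: polycarbonyl compounds are drawn as keto tautomers; metal enolates pre-formed before the electrophile is added are numbered as intermediates and drawn with O–metal bonds, while salts present only in equilibrium (alkoxide, phenoxide, carboxylate) are treated as forms of their parent compound.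

**Route**

Step 1
Reactants: 1 12-hydroxydodecanoic acid
Product: 2 12-(benzyloxy)dodecanoic acid
Conditions: KOH (powdered, 5 equiv), BnBr (2 equiv), toluene, reflux; then H2O, 2 M HCl
Reagents that add atoms: benzyl bromide, BrCc1ccccc1
Why: Williamson ether synthesis in which the primary alkoxide is benzylated while the carboxyl group stays as its poorly nucleophilic potassium salt in toluene, so that acidification should return the ether acid.

Step 2
Reactants: 2 12-(benzyloxy)dodecanoic acid; 3 potassium monomethyl malonate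
Product: 7 methyl 14-(benzyloxy)-3-oxotetradecanoate, via acyl imidazolide 4 (not isolated), via magnesium malonate chelate 5 (not isolated), via acylmalonate half ester 6 (not isolated)
Conditions: 1,1'-carbonyldiimidazole (1.1 equiv), THF, rt; then 3 (2 equiv) premixed with MgCl2 and Et3N in MeCN, rt; 1 M HCl
Reagents that add atoms: none
Why: Masamune–Brooks homologation, in which the acyl imidazolide C-acylates the magnesium enolate of the malonate half ester and the acylmalonate loses CO2 on acidic work-up, a standard way from an acid to its β-keto ester that leaves the benzyl ether alone.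

Step 3
Reactants: 7 methyl 14-(benzyloxy)-3-oxotetradecanoate
Product: 8 methyl (3R)-14-(benzyloxy)-3-hydroxytetradecanoate
Conditions: H2 (10 bar), RuCl2[(R)-BINAP] (0.5 mol%), MeOH, 50 °C
Reagents that add atoms: none
Why: Noyori asymmetric hydrogenation of a β-keto ester, in which chelation of ketone and ester to the (R)-BINAP–ruthenium hydride exposes one ketone face and should set the carbinol centre as (R), as is general for 3-oxoalkanoates with this ligand antipode, while the benzyl ether is inert to the homogeneous catalyst.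

Step 4
Reactants: 8 methyl (3R)-14-(benzyloxy)-3-hydroxytetradecanoate
Product: 9 methyl (3R)-14-(benzyloxy)-3-[(tert-butyldimethylsilyl)oxy]tetradecanoate
Conditions: TBSCl, imidazole, DMF, rt
Reagents that add atoms: tert-butyldimethylsilyl chloride, CC(C)(C)[Si](C)(C)Cl
Why: Imidazole-promoted silylation of a secondary alcohol, which blocks retro-aldol cleavage and dehydration of the β-hydroxy carbonyl unit in the basic steps that follow.

Step 5
Reactants: 9 methyl (3R)-14-(benzyloxy)-3-[(tert-butyldimethylsilyl)oxy]tetradecanoate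
Product: 10 (3R)-14-(benzyloxy)-3-[(tert-butyldimethylsilyl)oxy]-N-methoxy-N-methyltetradecanamide
Conditions: MeNH(OMe)·HCl (2 equiv), iPrMgCl (4 equiv), THF, −20 → 0 °C; aq. NH4Cl
Reagents that add atoms: N,O-dimethylhydroxylamine hydrochloride, CNOC.Cl
Why: Direct ester aminolysis to the Weinreb amide by the chloromagnesium amide generated from the hydroxylamine salt and iPrMgCl, a weakly basic nucleophile that at low temperature should leave the β-silyloxy group and the stereocentre intact.

Step 6
Reactants: 11 2,2,6-trimethyl-4H-1,3-dioxin-4-one; 12 acetyl chloride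
Product: 14 2,2-dimethyl-6-(2-oxopropyl)-4H-1,3-dioxin-4-one, via lithium dienolate 13 (not isolated)
Conditions: 11 (2 equiv), LiN(SiMe3)2 (2 equiv), THF, −78 °C; then 12 (1 equiv), −78 °C; 1 M HCl
Reagents that add atoms: none
Why: γ-Deprotonation of the vinylogous ester gives the extended dienolate, which undergoes Claisen-type C-acylation at its terminal carbon, two equivalents of dienolate being used because the product is more acidic than 11.

Step 7
Reactants: 10 (3R)-14-(benzyloxy)-3-[(tert-butyldimethylsilyl)oxy]-N-methoxy-N-methyltetradecanamide; 14 2,2-dimethyl-6-(2-oxopropyl)-4H-1,3-dioxin-4-one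
Product: 16 6-[(6R)-17-(benzyloxy)-6-[(tert-butyldimethylsilyl)oxy]-2,4-dioxoheptadecyl]-2,2-dimethyl-4H-1,3-dioxin-4-one, via dilithium dianion 15 (not isolated)
Conditions: 14 (2.5 equiv), LiN(iPr)2 (5 equiv), THF, −78 → −40 °C; then 10, −40 °C; AcOH, −78 °C
Reagents that add atoms: none
Why: Crossed Claisen condensation in which the terminal carbon of the dianion, the site deprotonated last and therefore the most nucleophilic, adds to the Weinreb amide, whose chelated tetrahedral adduct prevents over-addition and collapses on quench to the 1,3-diketone, excess dianion making up for proton transfer to the acidic product.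

Step 8
Reactants: 16 6-[(6R)-17-(benzyloxy)-6-[(tert-butyldimethylsilyl)oxy]-2,4-dioxoheptadecyl]-2,2-dimethyl-4H-1,3-dioxin-4-one
Product: 18 5-[(2R)-13-(benzyloxy)-2-[(tert-butyldimethylsilyl)oxy]tridecyl]-7-hydroxy-2,2-dimethyl-4H-1,3-benzodioxin-4-one, via aldol carbinol 17 (not isolated)
Conditions: Et3N (5 equiv), CH2Cl2, rt
Reagents that add atoms: none
Why: Triethylamine removes a proton from the doubly activated CH2 between the dioxinone and the first ketone of 16 (future C7); the dienolate attacks the distal ketone (future C4a) through the dioxinone α-carbon (future C8a) to give carbinol 17, which loses water and enolises the remaining ketone (future C6) to the phenol of 18. The closest known reaction type is the amine-mediated aldol aromatisation of diketo-dioxinones to acetonide-masked β-resorcylates, a laboratory counterpart of polyketide cyclisation. The one ring formed, the benzene ring, closes in the 6-(enolexo)-exo-trig aldol mode. No stereocentre is created, because the carbinol carbon of 17 becomes aromatic, and the silyloxy-bearing carbon is not α to any carbonyl and so cannot epimerise. The step needs C–C closure rather than O-cyclisation to a pyranone, loss of acetone to an acyl ketene or β-elimination of the silyloxy group: the cis enol ether fixed in the dioxinone ring holds C8a within reach of the ketone, room temperature leaves the dioxinone intact, and the weak amine ionises only the doubly activated methylenes and not the CH2 next to the silyloxy carbon. Because the acetonide ties the C1 carboxyl and the C8 oxygen together, the C6 hydroxyl emerges as the only free phenol.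

Step 9
Reactants: 18 5-[(2R)-13-(benzyloxy)-2-[(tert-butyldimethylsilyl)oxy]tridecyl]-7-hydroxy-2,2-dimethyl-4H-1,3-benzodioxin-4-one
Product: 19 5-[(2R)-13-(benzyloxy)-2-[(tert-butyldimethylsilyl)oxy]tridecyl]-7-methoxy-2,2-dimethyl-4H-1,3-benzodioxin-4-one
Conditions: MeI, K2CO3, acetone, rt
Reagents that add atoms: iodomethane, CI
Why: Williamson O-methylation of the only free phenol, the other phenolic oxygen being locked in the acetonide, so that no regioselectivity question arises.

Step 10
Reactants: 19 5-[(2R)-13-(benzyloxy)-2-[(tert-butyldimethylsilyl)oxy]tridecyl]-7-methoxy-2,2-dimethyl-4H-1,3-benzodioxin-4-one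
Product: 21 (3R)-3-[11-(benzyloxy)undecyl]-8-hydroxy-6-methoxy-3,4-dihydro-1H-isochromen-1-one, via free secondary alcohol 20 (not isolated)
Conditions: Bu4NF (1.5 equiv), THF, 0 °C → rt; then 1 M HCl
Reagents that add atoms: none
Why: Fluoride desilylation followed by intramolecular transacylation, in which the C3 alkoxide attacks the activated aryl ester carbonyl of the benzodioxinone in a 6-exo-trig closure and expels acetone and the C8 phenoxide, with retention at C3 because its C–O bond is not broken.

Step 11
Reactants: 21 (3R)-3-[11-(benzyloxy)undecyl]-8-hydroxy-6-methoxy-3,4-dihydro-1H-isochromen-1-one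
Product: 22 (3R)-8-hydroxy-3-(11-hydroxyundecyl)-6-methoxy-3,4-dihydro-1H-isochromen-1-one
Conditions: H2 (1 atm), Pd/C (10% palladium on carbon), EtOAc, rt
Reagents that add atoms: none
Why: Catalytic hydrogenolysis of the benzyl ether, under which the homobenzylic lactone C3–O bond, the phenol and the aryl methyl ether should be inert at 1 atm and rt.

**Compound list**

1 | 12-hydroxydodecanoic acid | OCCCCCCCCCCCC(=O)O | starting material
2 | 12-(benzyloxy)dodecanoic acid | OC(=O)CCCCCCCCCCCOCc1ccccc1 | intermediate
3 | potassium monomethyl malonate | COC(=O)CC(=O)[O-].[K+] | starting material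
4 | 1-[12-(benzyloxy)dodecanoyl]-1H-imidazole (not isolated) | O=C(CCCCCCCCCCCOCc1ccccc1)n1ccnc1 | intermediate
5 | magnesium chelate of the monomethyl malonate dianion (not isolated) | COC1=CC(=O)O[Mg]O1 | intermediate
6 | 14-(benzyloxy)-2-(methoxycarbonyl)-3-oxotetradecanoic acid, present as its magnesium chelate (not isolated) | COC(=O)C(C(=O)O)C(=O)CCCCCCCCCCCOCc1ccccc1 | intermediate
7 | methyl 14-(benzyloxy)-3-oxotetradecanoate | COC(=O)CC(=O)CCCCCCCCCCCOCc1ccccc1 | intermediate
8 | methyl (3R)-14-(benzyloxy)-3-hydroxytetradecanoate | COC(=O)C[C@H](O)CCCCCCCCCCCOCc1ccccc1 | intermediate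
9 | methyl (3R)-14-(benzyloxy)-3-[(tert-butyldimethylsilyl)oxy]tetradecanoate | COC(=O)C[C@H](O[Si](C)(C)C(C)(C)C)CCCCCCCCCCCOCc1ccccc1 | intermediate
10 | (3R)-14-(benzyloxy)-3-[(tert-butyldimethylsilyl)oxy]-N-methoxy-N-methyltetradecanamide | CON(C)C(=O)C[C@H](O[Si](C)(C)C(C)(C)C)CCCCCCCCCCCOCc1ccccc1 | intermediate
11 | 2,2,6-trimethyl-4H-1,3-dioxin-4-one | CC1=CC(=O)OC(C)(C)O1 | starting material
12 | acetyl chloride | CC(=O)Cl | starting material
13 | lithium 2,2-dimethyl-6-methylidene-6H-1,3-dioxin-4-olate (not isolated) | C=C1C=C(O[Li])OC(C)(C)O1 | intermediate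
14 | 2,2-dimethyl-6-(2-oxopropyl)-4H-1,3-dioxin-4-one | CC(=O)CC1=CC(=O)OC(C)(C)O1 | intermediate
15 | dilithium dienolate of 14, O,O'-dilithiated 6-(2-hydroxyprop-2-en-1-ylidene)-2,2-dimethyl-6H-1,3-dioxin-4-ol (not isolated) | C=C(O[Li])C=C1C=C(O[Li])OC(C)(C)O1 | intermediate
16 | 6-[(6R)-17-(benzyloxy)-6-[(tert-butyldimethylsilyl)oxy]-2,4-dioxoheptadecyl]-2,2-dimethyl-4H-1,3-dioxin-4-one | CC1(C)OC(=O)C=C(CC(=O)CC(=O)C[C@H](O[Si](C)(C)C(C)(C)C)CCCCCCCCCCCOCc2ccccc2)O1 | intermediate
17 | 5-[(2R)-13-(benzyloxy)-2-[(tert-butyldimethylsilyl)oxy]tridecyl]-5-hydroxy-2,2-dimethyl-5,6-dihydro-4H-1,3-benzodioxine-4,7(8H)-dione, both C-5 epimers (not isolated) | CC1(C)OC(=O)C2=C(O1)CC(=O)CC2(O)C[C@H](O[Si](C)(C)C(C)(C)C)CCCCCCCCCCCOCc3ccccc3 | intermediate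
18 | 5-[(2R)-13-(benzyloxy)-2-[(tert-butyldimethylsilyl)oxy]tridecyl]-7-hydroxy-2,2-dimethyl-4H-1,3-benzodioxin-4-one | CC1(C)OC(=O)c2c(C[C@H](O[Si](C)(C)C(C)(C)C)CCCCCCCCCCCOCc3ccccc3)cc(O)cc2O1 | intermediate
19 | 5-[(2R)-13-(benzyloxy)-2-[(tert-butyldimethylsilyl)oxy]tridecyl]-7-methoxy-2,2-dimethyl-4H-1,3-benzodioxin-4-one | CC1(C)OC(=O)c2c(C[C@H](O[Si](C)(C)C(C)(C)C)CCCCCCCCCCCOCc3ccccc3)cc(OC)cc2O1 | intermediate
20 | 5-[(2R)-13-(benzyloxy)-2-hydroxytridecyl]-7-methoxy-2,2-dimethyl-4H-1,3-benzodioxin-4-one (not isolated) | CC1(C)OC(=O)c2c(C[C@H](O)CCCCCCCCCCCOCc3ccccc3)cc(OC)cc2O1 | intermediate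
21 | (3R)-3-[11-(benzyloxy)undecyl]-8-hydroxy-6-methoxy-3,4-dihydro-1H-isochromen-1-one | COc1cc(O)c2c(c1)C[C@@H](CCCCCCCCCCCOCc3ccccc3)OC2=O | intermediate
22 | (3R)-8-hydroxy-3-(11-hydroxyundecyl)-6-methoxy-3,4-dihydro-1H-isochromen-1-one | COc1cc(O)c2c(c1)C[C@@H](CCCCCCCCCCCO)OC2=O | target

**Step count**

Total: 11 steps. Longest linear sequence: 10 steps (steps 1–5 and 7–11, from 1 to 22); step 6 is the one-step side branch.

**Steps most likely to fail, with fallbacks**

Step 7. Proton transfer from the acidic product or from the amide α-CH2 to the dianion may stall the condensation, and enolisation of the amide could lead to β-elimination of the silyloxy group. The fallback replaces acylation by aldol addition and oxidation. Setting out from 9, iBu2AlH (CH2Cl2, −78 °C) should stop at the aldehyde (3R)-14-(benzyloxy)-3-[(tert-butyldimethylsilyl)oxy]tetradecanal F1. F1 is added at −78 °C to dianion 15 (made from 14 as in step 7); this aldol addition is much faster than amide acylation and gives the β-hydroxy ketone 6-[(6R)-17-(benzyloxy)-6-[(tert-butyldimethylsilyl)oxy]-4-hydroxy-2-oxoheptadecyl]-2,2-dimethyl-4H-1,3-dioxin-4-one F2 as a mixture of carbinol epimers. Oxidation with Dess–Martin periodinane (CH2Cl2, NaHCO3) removes that stereocentre and comes back to the route at 16.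

Step 8. The cascade may stop at the carbinol stage without dehydration, or ring closure through oxygen to a pyranone may compete with the aldol. The fallback keeps the C4a–C8a aldol but runs it on an open-chain ester. Setting out from 16, heating with methanol in toluene (100–110 °C) expels acetone in a retro-hetero-Diels–Alder reaction to the acyl ketene (9R)-20-(benzyloxy)-9-[(tert-butyldimethylsilyl)oxy]icos-1-ene-1,3,5,7-tetrone F3, which methanol traps as methyl (9R)-20-(benzyloxy)-9-[(tert-butyldimethylsilyl)oxy]-3,5,7-trioxoicosanoate F4. Cs2CO3 in MeOH at rt, then AcOH, closes the same bond by aldol condensation of the triketo ester (the mild carbonate favouring aldol over Claisen closure) and should give methyl 2-[(2R)-13-(benzyloxy)-2-[(tert-butyldimethylsilyl)oxy]tridecyl]-4,6-dihydroxybenzoate F5. One equivalent of MeI with K2CO3 in acetone methylates the hydroxyl para to the ester, the ortho one being hydrogen-bonded, to methyl 2-[(2R)-13-(benzyloxy)-2-[(tert-butyldimethylsilyl)oxy]tridecyl]-6-hydroxy-4-methoxybenzoate F6. Bu4NF in THF then frees the alcohol methyl 2-[(2R)-13-(benzyloxy)-2-hydroxytridecyl]-6-hydroxy-4-methoxybenzoate F7, which lactonises (helped by catalytic TsOH in warm toluene if needed) and comes back to the route at 21.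

Step 10. Desilylation may occur without ring closure, the alkoxide being protonated by water in the fluoride reagent before it acylates, or adventitious hydroxide may open the dioxinone. The fallback separates the events and closes the lactone by acid catalysis. Setting out from 19, KOH in DMSO–H2O at 80 °C hydrolyses the acetonide ester to 2-[(2R)-13-(benzyloxy)-2-[(tert-butyldimethylsilyl)oxy]tridecyl]-6-hydroxy-4-methoxybenzoic acid F8. Aqueous HF in MeCN removes the silyl group to give 2-[(2R)-13-(benzyloxy)-2-hydroxytridecyl]-6-hydroxy-4-methoxybenzoic acid F9, and this δ-hydroxy acid closes under TsOH in toluene, coming back to the route at 21.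

Further compounds
F1 | step 7 | (3R)-14-(benzyloxy)-3-[(tert-butyldimethylsilyl)oxy]tetradecanal | O=CC[C@H](O[Si](C)(C)C(C)(C)C)CCCCCCCCCCCOCc1ccccc1
F2 | step 7 | 6-[(6R)-17-(benzyloxy)-6-[(tert-butyldimethylsilyl)oxy]-4-hydroxy-2-oxoheptadecyl]-2,2-dimethyl-4H-1,3-dioxin-4-one, both C-4 epimers | CC1(C)OC(=O)C=C(CC(=O)CC(O)C[C@H](O[Si](C)(C)C(C)(C)C)CCCCCCCCCCCOCc2ccccc2)O1
F3 | step 8 | (9R)-20-(benzyloxy)-9-[(tert-butyldimethylsilyl)oxy]icos-1-ene-1,3,5,7-tetrone | O=C=CC(=O)CC(=O)CC(=O)C[C@H](O[Si](C)(C)C(C)(C)C)CCCCCCCCCCCOCc1ccccc1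
F4 | step 8 | methyl (9R)-20-(benzyloxy)-9-[(tert-butyldimethylsilyl)oxy]-3,5,7-trioxoicosanoate | COC(=O)CC(=O)CC(=O)CC(=O)C[C@H](O[Si](C)(C)C(C)(C)C)CCCCCCCCCCCOCc1ccccc1
F5 | step 8 | methyl 2-[(2R)-13-(benzyloxy)-2-[(tert-butyldimethylsilyl)oxy]tridecyl]-4,6-dihydroxybenzoate | COC(=O)c1c(O)cc(O)cc1C[C@H](O[Si](C)(C)C(C)(C)C)CCCCCCCCCCCOCc2ccccc2
F6 | step 8 | methyl 2-[(2R)-13-(benzyloxy)-2-[(tert-butyldimethylsilyl)oxy]tridecyl]-6-hydroxy-4-methoxybenzoate | COC(=O)c1c(O)cc(OC)cc1C[C@H](O[Si](C)(C)C(C)(C)C)CCCCCCCCCCCOCc2ccccc2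
F7 | step 8 | methyl 2-[(2R)-13-(benzyloxy)-2-hydroxytridecyl]-6-hydroxy-4-methoxybenzoate | COC(=O)c1c(O)cc(OC)cc1C[C@H](O)CCCCCCCCCCCOCc2ccccc2
F8 | step 10 | 2-[(2R)-13-(benzyloxy)-2-[(tert-butyldimethylsilyl)oxy]tridecyl]-6-hydroxy-4-methoxybenzoic acid | OC(=O)c1c(O)cc(OC)cc1C[C@H](O[Si](C)(C)C(C)(C)C)CCCCCCCCCCCOCc2ccccc2
F9 | step 10 | 2-[(2R)-13-(benzyloxy)-2-hydroxytridecyl]-6-hydroxy-4-methoxybenzoic acid | OC(=O)c1c(O)cc(OC)cc1C[C@H](O)CCCCCCCCCCCOCc2ccccc2
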